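**Plan**
- Cuts: the C3–O ester bond (angelate) and the C2–O bond last, then the C3–C4 bond of ring A. At the 3-oxo/18-al level, quaternary C4 (CH3 and CHO) beside the C3 carbonyl is the product pattern of a 1,2-acyl shift. Ring A (C1–C2–C3–C4–C5–C10) is therefore traced to a seven-membered 4,19-epoxy-3-ketone ring C1–C2–C3–C19–C4–C5–C10.
- That ring is traced to ring A of cheap andrographolide: its axial C19 is joined to C3 (cyclopropanol) and the old C3–C4 bond is then cleaved with release of ring strain.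
- Forward order: side chain to the silyl-protected 13Z-15,16-diol; ring A 6 → 7 → 6; oxygen at C2; reduction at C3; angelate; desilylation. Ring B and all skeletal carbons are those of andrographolide.
- Stereochemistry: C5, C9 and C10 are inherited and the 13Z geometry comes from the butenolide ring. C4 is inverted by β-face epoxidation (anti to C20) and anti acyl shift. C2 and C3 follow from approach anti to the α-axial methyls on C4 and C10.

Key step: step 10

Remark: labdane numbering is used; α is the face of the angular methyl C20 (the series is that of andrographolide); C18 is the equatorial and C19 the axial carbon on C4, so the carbon called C19 up to compound 11 is called C18 from compound 12 on.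

**Step 1**
Reactants: 1 andrographolide
Product: 2 3,14,19-tri-O-acetylandrographolide
Conditions: Ac2O, pyridine, 0 °C to rt
Reagents that add atoms: acetic anhydride CC(=O)OC(C)=O
Why: Exhaustive O-acetylation (acyl transfer) masks the 3- and 19-hydroxyls and turns the allylic 14-hydroxyl into the leaving group needed in step 2, with no stereocentre touched.

**Step 2**
Reactants: 2 3,14,19-tri-O-acetylandrographolide
Product: 3 3,19-di-O-acetyl-14-deoxyandrographolide (Δ13 butenolide, C12 saturated)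
Conditions: NaBH4, THF–MeOH, 0 °C
Reagents that add atoms: none
Why: Conjugate hydride addition at C12 of the α-alkylidene lactone followed by E1cB loss of the 14-acetate (net SN2′ reduction) should move the double bond into the lactone ring, which removes the C14 stereocentre and holds C15 and C16 cis on the new alkene.

**Step 3**
Reactants: 3 3,19-di-O-acetyl-14-deoxyandrographolide
Product: 4 labda-8(17),13Z-diene-3α,15,16,19-tetraol
Conditions: i-Bu2AlH (10 equiv), CH2Cl2, −78 to 0 °C; aq. KNaC4H4O6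
Reagents that add atoms: none
Why: 1,2-Reduction of the butenolide past the lactol stage with excess aluminium hydride should give the Z-2-ene-1,4-diol (geometry fixed by the former ring) while both acetates are cleaved reductively in the same operation.

**Step 4**
Reactants: 4 labda-8(17),13Z-diene-3α,15,16,19-tetraol
Product: 5 15,16-bis(tert-butyldiphenylsilyloxy)labda-8(17),13Z-diene-3α,19-diol
Conditions: TBDPSCl (2.1 equiv), imidazole, CH2Cl2–DMF, −20 to 0 °C
Reagents that add atoms: tert-butyl(chloro)diphenylsilane CC(C)(C)[Si](Cl)(c1ccccc1)c1ccccc1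
Why: Sterically governed silylation should take the two unhindered allylic primary hydroxyls well before the axial neopentyl 19-OH and the secondary 3-OH.

**Step 5**
Reactants: 5 15,16-bis(TBDPS-oxy)labda-8(17),13Z-diene-3α,19-diol
Product: 6 19-iodo-15,16-bis(TBDPS-oxy)labda-8(17),13Z-dien-3α-ol
Conditions: PPh3, I2, imidazole, toluene, 80 °C
Reagents that add atoms: iodine II
Why: Appel-type (Garegg–Samuelsson) iodination, in which only the primary 19-oxyphosphonium can be displaced by iodide and the hindered secondary 3-OH is returned on work-up.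

**Step 6**
Reactants: 6 19-iodo-15,16-bis(TBDPS-oxy)labda-8(17),13Z-dien-3α-ol
Product: 7 19-iodo-15,16-bis(TBDPS-oxy)labda-8(17),13Z-dien-3-one
Conditions: Dess–Martin periodinane, pyridine, CH2Cl2, rt
Reagents that add atoms: none
Why: Dess–Martin oxidation of the secondary alcohol gives a β-iodo ketone that cannot eliminate because C4 is quaternary.

**Step 7**
Reactants: 7 19-iodo-15,16-bis(TBDPS-oxy)labda-8(17),13Z-dien-3-one
Product: 8 3α,19-cyclo-15,16-bis(TBDPS-oxy)labda-8(17),13Z-dien-3β-ol (cyclopropanol C3–C4–C19)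
Conditions: SmI2 (2.5 equiv), HMPA, THF, −78 to 0 °C; aq. NH4Cl
Reagents that add atoms: none
Why: Reductive 3-exo cyclisation of a β-halo ketone (ketyl/Barbier type, known for bicyclic cyclopropanols from 2-halomethyl cycloalkanones) should join C19 to C3; because C19 sits on the α face of C4 the three-membered ring can only form cis-fused on that face, which sets C3 (OH β).

**Step 8**
Reactants: 8 cyclopropanol
Product: 10 seven-membered enone with ring C1–C2–C3(=O)–C19H=C4(CH3)–C5–C10, via β-chloro ketone 9 (not isolated)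
Conditions: FeCl3 (2.2 equiv), pyridine (1 equiv), DMF, 0 °C; then NaOAc, MeOH, reflux
Reagents that add atoms: none
Why: Saegusa–Ito-type oxidative ring expansion, in which one-electron oxidation gives the cyclopropyloxy radical, β-scission of the internal C3–C4 bond releases the ring strain towards the tertiary C4 radical (not the primary C19 radical), and chlorine transfer followed by E1cB elimination places the alkene at C19=C4 in conjugation with C3=O.

**Step 9**
Reactants: 10 seven-membered enone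
Product: 11 4β,19β-epoxy seven-membered ketone
Conditions: 30% H2O2, NaOH (cat.), MeOH–THF, 0 °C to rt
Reagents that add atoms: hydrogen peroxide OO
Why: Weitz–Scheffer nucleophilic epoxidation touches only the enone and hydroperoxide should add to C4 from the β face, anti to the α-axial angular methyl C20 on C10, which fixes both epoxide centres.

**Step 10**
Reactants: 11 4β,19β-epoxy seven-membered ketone
Product: 12 15,16-bis(TBDPS-oxy)-3-oxolabda-8(17),13Z-dien-18-al (4α-CH3, 4β-CHO)
Conditions: BF3·OEt2 (0.5 equiv), CH2Cl2, −78 to −20 °C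
Reagents that add atoms: none
Why: BF3 coordinates the epoxide oxygen and the C4–O bond, the one leading to a tertiary cation remote from the carbonyl, ionises while the acyl carbon C3 shifts from C19 to C4 and C19 collapses to the aldehyde, so that C19 leaves the ring and becomes the formyl carbon (C18 from here on). The closest known reaction type is the Lewis-acid rearrangement of cyclic α,β-epoxy ketones to ring-contracted 2-formyl ketones, a Meinwald-type semipinacol 1,2-acyl shift. Ring A closes by forming the C3–C4 bond in a suprafacial 1,2-shift through a three-centre transition state, which contracts the seven-membered ring C1–C2–C3–C19–C4–C5–C10 to the six-membered ring C1–C2–C3–C4–C5–C10. The only new stereocentre, quaternary C4, is set stereospecifically: C3 enters anti to the departing β-oxygen, so the methyl ends α (axial) and the formyl group β (equatorial), the inverse of andrographolide, the information coming from the epoxide face fixed in step 9 by C20. The step needs acyl migration to win over hydride migration from C19 (which would give a 3,19-diketone) and over proton loss to an allylic alcohol; this should be secured by the higher migratory aptitude of the acyl group in cyclic epoxy ketones, by the strain relief on going from seven to six ring atoms, and by the low temperature, which also spares the exocyclic alkene and the silyl ethers.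

**Step 11**
Reactants: 12 3-oxo-18-al
Product: 13 18-hydroxy-15,16-bis(TBDPS-oxy)labda-8(17),13Z-dien-3-one
Conditions: LiAlH(O-t-Bu)3 (1.1 equiv), THF, −78 °C
Reagents that add atoms: none
Why: Chemoselective hydride reduction of the aldehyde beside the hindered ketone with a bulky alkoxyaluminium hydride at low temperature, done at once so that the 2-formyl ketone cannot lose its formyl group.

**Step 12**
Reactants: 13 18-hydroxy-3-ketone
Product: 14 3,18-bis(tert-butyldimethylsilyloxy)-15,16-bis(TBDPS-oxy)labda-2,8(17),13Z-triene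
Conditions: TBSOTf (2.5 equiv), Et3N, CH2Cl2, 0 °C to rt
Reagents that add atoms: tert-butyldimethylsilyl trifluoromethanesulfonate CC(C)(C)[Si](C)(C)OS(=O)(=O)C(F)(F)F
Why: One operation silylates the neopentyl 18-OH and converts the ketone into its silyl enol ether (soft enolisation), which can only form towards C2 because C4 is quaternary.

**Step 13**
Reactants: 14 silyl enol ether
Product: 16 2β,18-bis(TBS-oxy)-15,16-bis(TBDPS-oxy)labda-8(17),13Z-dien-3-one, via epoxy silyl ether 15 (not isolated)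
Conditions: dimethyldioxirane (1.05 equiv), acetone–CH2Cl2, −78 °C; then pyridinium p-toluenesulfonate (cat.), 0 °C
Reagents that add atoms: dimethyldioxirane CC1(C)OO1
Why: Rubottom oxidation, in which the electron-rich enol ether should be epoxidised much faster than the two remaining alkenes, from the β face because the α face at C2 is blocked by the syn-axial methyls on C4 and C10, and acid-triggered opening with 1,4 O-to-O silyl shift gives the equatorial 2β-silyloxy ketone.

**Step 14**
Reactants: 16 2β-silyloxy-3-ketone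
Product: 17 2β,18-bis(TBS-oxy)-15,16-bis(TBDPS-oxy)labda-8(17),13Z-dien-3α-ol
Conditions: NaBH4, MeOH–CH2Cl2, −20 to 0 °C
Reagents that add atoms: none
Why: Borohydride reduction with axial hydride delivery from the β face, the α face being shielded by the axial methyl on C4, should give the equatorial 3α-alcohol trans to the 2β-silyloxy group.

**Step 15**
Reactants: 17 3α-alcohol; 18 angelic acid
Product: 20 2β,18-bis(TBS-oxy)-15,16-bis(TBDPS-oxy)labda-8(17),13Z-dien-3α-yl angelate, via angelic 2,4,6-trichlorobenzoic anhydride 19 (not isolated)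
Conditions: 18, 2,4,6-trichlorobenzoyl chloride, Et3N, toluene, rt; then 17, 80 °C
Reagents that add atoms: none
Why: Yamaguchi-type esterification through the mixed anhydride, run without a nucleophilic amine catalyst, should acylate the only free hydroxyl (3-OH) without isomerising the Z double bond of the angelate to the tiglate.

**Step 16**
Reactants: 20 silylated angelate
Product: 21 target, 2β,15,16,18-tetrahydroxylabda-8(17),13Z-dien-3α-yl angelate (CNP0324138.1)
Conditions: HF·pyridine, pyridine, THF, 0 °C to rt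
Reagents that add atoms: none
Why: Fluoride cleavage of all four silyl ethers under buffered, weakly acidic conditions should avoid migration of the 3-O-angelate to the neighbouring 2- or 18-hydroxyl.

**Compound list**
1 | andrographolide | C=C1CC[C@H]2[C@@](C)(CC[C@@H](O)[C@@]2(C)CO)[C@@H]1C/C=C/3\[C@@H](COC3=O)O | starting material
2 | 3,14,19-tri-O-acetylandrographolide | C=C1CC[C@H]2[C@@](C)(CC[C@@H](OC(C)=O)[C@@]2(C)COC(C)=O)[C@@H]1C/C=C/3\[C@@H](COC3=O)OC(C)=O | intermediate
3 | 3,19-di-O-acetyl-14-deoxyandrographolide | C=C1CC[C@H]2[C@@](C)(CC[C@@H](OC(C)=O)[C@@]2(C)COC(C)=O)[C@@H]1CCC3=CCOC3=O | intermediate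
4 | labda-8(17),13Z-diene-3α,15,16,19-tetraol | C=C1CC[C@H]2[C@@](C)(CC[C@@H](O)[C@@]2(C)CO)[C@@H]1CC/C(=C/CO)CO | intermediate
5 | 15,16-bis(TBDPS-oxy)labda-8(17),13Z-diene-3α,19-diol | C=C1CC[C@H]2[C@@](C)(CC[C@@H](O)[C@@]2(C)CO)[C@@H]1CC/C(=C/CO[Si](c4ccccc4)(c4ccccc4)C(C)(C)C)CO[Si](c4ccccc4)(c4ccccc4)C(C)(C)C | intermediate
6 | 19-iodo-15,16-bis(TBDPS-oxy)labda-8(17),13Z-dien-3α-ol | C=C1CC[C@H]2[C@@](C)(CC[C@@H](O)[C@@]2(C)CI)[C@@H]1CC/C(=C/CO[Si](c4ccccc4)(c4ccccc4)C(C)(C)C)CO[Si](c4ccccc4)(c4ccccc4)C(C)(C)C | intermediate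
7 | 19-iodo-15,16-bis(TBDPS-oxy)labda-8(17),13Z-dien-3-one | C=C1CC[C@H]2[C@@](C)(CCC(=O)[C@@]2(C)CI)[C@@H]1CC/C(=C/CO[Si](c4ccccc4)(c4ccccc4)C(C)(C)C)CO[Si](c4ccccc4)(c4ccccc4)C(C)(C)C | intermediate
8 | 3α,19-cyclo-15,16-bis(TBDPS-oxy)labda-8(17),13Z-dien-3β-ol (cyclopropanol, CH2-19 on the α face) | C=C1CC[C@H]2[C@@](C)(CC[C@@]3(O)C[C@@]23C)[C@@H]1CC/C(=C/CO[Si](c4ccccc4)(c4ccccc4)C(C)(C)C)CO[Si](c4ccccc4)(c4ccccc4)C(C)(C)C | intermediate
9 | seven-membered 4-chloro-4-methyl-3-ketone, ring C1–C2–C3(=O)–C19H2–C4(Cl)(CH3)–C5–C10, C4 epimers, not isolated | C=C1CC[C@H]2[C@@](C)(CCC(=O)CC2(C)Cl)[C@@H]1CC/C(=C/CO[Si](c4ccccc4)(c4ccccc4)C(C)(C)C)CO[Si](c4ccccc4)(c4ccccc4)C(C)(C)C | intermediate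
10 | seven-membered enone, ring C1–C2–C3(=O)–C19H=C4(CH3)–C5–C10 | C=C1CC[C@H]2[C@@](C)(CCC(=O)C=C2C)[C@@H]1CC/C(=C/CO[Si](c4ccccc4)(c4ccccc4)C(C)(C)C)CO[Si](c4ccccc4)(c4ccccc4)C(C)(C)C | intermediate
11 | 4β,19β-epoxide of 10 | C=C1CC[C@H]2[C@@](C)(CCC(=O)[C@@H]3O[C@]23C)[C@@H]1CC/C(=C/CO[Si](c4ccccc4)(c4ccccc4)C(C)(C)C)CO[Si](c4ccccc4)(c4ccccc4)C(C)(C)C | intermediate
12 | 15,16-bis(TBDPS-oxy)-3-oxolabda-8(17),13Z-dien-18-al (4α-CH3, 4β-CHO) | C=C1CC[C@H]2[C@@](C)(CCC(=O)[C@]2(C)C=O)[C@@H]1CC/C(=C/CO[Si](c4ccccc4)(c4ccccc4)C(C)(C)C)CO[Si](c4ccccc4)(c4ccccc4)C(C)(C)C | intermediate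
13 | 18-hydroxy-15,16-bis(TBDPS-oxy)labda-8(17),13Z-dien-3-one | C=C1CC[C@H]2[C@@](C)(CCC(=O)[C@]2(C)CO)[C@@H]1CC/C(=C/CO[Si](c4ccccc4)(c4ccccc4)C(C)(C)C)CO[Si](c4ccccc4)(c4ccccc4)C(C)(C)C | intermediate
14 | 3,18-bis(TBS-oxy)-15,16-bis(TBDPS-oxy)labda-2,8(17),13Z-triene | C=C1CC[C@H]2[C@@](C)(CC=C(O[Si](C)(C)C(C)(C)C)[C@]2(C)CO[Si](C)(C)C(C)(C)C)[C@@H]1CC/C(=C/CO[Si](c4ccccc4)(c4ccccc4)C(C)(C)C)CO[Si](c4ccccc4)(c4ccccc4)C(C)(C)C | intermediate
15 | 2β,3β-epoxy-3α,18-bis(TBS-oxy)-15,16-bis(TBDPS-oxy)labda-8(17),13Z-diene, not isolated | C=C1CC[C@H]2[C@@](C)(C[C@@H]3O[C@]3(O[Si](C)(C)C(C)(C)C)[C@]2(C)CO[Si](C)(C)C(C)(C)C)[C@@H]1CC/C(=C/CO[Si](c4ccccc4)(c4ccccc4)C(C)(C)C)CO[Si](c4ccccc4)(c4ccccc4)C(C)(C)C | intermediate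
16 | 2β,18-bis(TBS-oxy)-15,16-bis(TBDPS-oxy)labda-8(17),13Z-dien-3-one | C=C1CC[C@H]2[C@@](C)(C[C@H](O[Si](C)(C)C(C)(C)C)C(=O)[C@]2(C)CO[Si](C)(C)C(C)(C)C)[C@@H]1CC/C(=C/CO[Si](c4ccccc4)(c4ccccc4)C(C)(C)C)CO[Si](c4ccccc4)(c4ccccc4)C(C)(C)C | intermediate
17 | 2β,18-bis(TBS-oxy)-15,16-bis(TBDPS-oxy)labda-8(17),13Z-dien-3α-ol | C=C1CC[C@H]2[C@@](C)(C[C@H](O[Si](C)(C)C(C)(C)C)[C@@H](O)[C@]2(C)CO[Si](C)(C)C(C)(C)C)[C@@H]1CC/C(=C/CO[Si](c4ccccc4)(c4ccccc4)C(C)(C)C)CO[Si](c4ccccc4)(c4ccccc4)C(C)(C)C | intermediate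
18 | angelic acid, (Z)-2-methylbut-2-enoic acid | C/C=C(/C)C(=O)O | starting material
19 | angelic 2,4,6-trichlorobenzoic anhydride, not isolated | C/C=C(/C)C(=O)OC(=O)c1c(Cl)cc(Cl)cc1Cl | intermediate
20 | 2β,18-bis(TBS-oxy)-15,16-bis(TBDPS-oxy)labda-8(17),13Z-dien-3α-yl angelate | C=C1CC[C@H]2[C@@](C)(C[C@H](O[Si](C)(C)C(C)(C)C)[C@@H](OC(=O)/C(C)=C\C)[C@]2(C)CO[Si](C)(C)C(C)(C)C)[C@@H]1CC/C(=C/CO[Si](c4ccccc4)(c4ccccc4)C(C)(C)C)CO[Si](c4ccccc4)(c4ccccc4)C(C)(C)C | intermediate
21 | 2β,15,16,18-tetrahydroxylabda-8(17),13Z-dien-3α-yl angelate (CNP0324138.1) | C=C1CC[C@H]2[C@@](C)(C[C@H](O)[C@@H](OC(=O)/C(C)=C\C)[C@]2(C)CO)[C@@H]1CC/C(=C/CO)CO | target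

**Totals**
Total step count: 16. Longest linear sequence: 16 steps (from andrographolide; angelic acid enters in step 15).

**Steps most likely to fail**

Step 7. The ketyl ring closure may be outrun by simple reduction of the carbon–iodine bond or of the ketone, or by a radical 1,2-acyl shift before the second electron arrives. The neopentyl iodination of step 5 that feeds it is also demanding. The fallback sets out from compound 5, avoids the iodide and comes back at compound 10. Both hydroxyls of 5 would be oxidised with Dess–Martin periodinane to the 3-oxo-19-al F1. K2CO3 in MeOH would remove the formyl group by retro-Claisen cleavage to the 19-nor-4β-methyl-3-ketone F2 (equatorial methyl). Me3SiI with (Me3Si)2NH under equilibrating conditions would give the tetrasubstituted Δ3 trimethylsilyl enol ether F3. Simmons–Smith cyclopropanation in the Furukawa form (Et2Zn, CH2I2, 1 equiv, 0 °C), expected on the β face and fastest at the enol ether, would give the siloxycyclopropane F4. Its oxidation with FeCl3 and elimination with NaOAc as in step 8 should give enone 10, the new methylene carbon taking the place of C19.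

Step 10. Hydride migration from C19 or proton loss from the C4 cation may compete with the acyl shift, and the Lewis acid may move the exocyclic double bond. The fallback sets out from compound 11, still closes ring A by contraction of the seven-membered ring, and comes back at compound 12. Reduction with NaBH4 and CeCl3·7H2O would give the epoxy alcohol F5; mainly the 3β-alcohol is expected, and either epimer serves because C3 is reoxidised. Me3SiCl and imidazole would give its trimethylsilyl ether F6. MeAl(OAr)2 (Ar = 4-bromo-2,6-di-tert-butylphenyl) in CH2Cl2 at −78 °C should induce the semipinacol rearrangement of the 2,3-epoxy silyl ether, the carbinol carbon C3 shifting anti to the epoxide oxygen to give the ring-contracted 3-silyloxy-18-al F7 with the same configuration at C4. Dilute HCl in the work-up would free the 3-hydroxy-18-al F8, and Dess–Martin oxidation returns 12.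

Step 13. The dioxirane may also epoxidise the 8(17) or the 13(14) double bond, and the silyl shift may be incomplete. The fallback sets out from compound 13, brings in the oxygen through the enolate and comes back at compound 16. TBSCl and imidazole would give the 18-silyl ether F9. KN(SiMe3)2 in THF at −78 °C followed by 2-(phenylsulfonyl)-3-phenyloxaziridine would hydroxylate the enolate from the β face to the 2β-hydroxy ketone F10, a reaction that leaves isolated alkenes alone. TBSOTf and 2,6-lutidine then give 16.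

**Further compounds**
F1 | step 7 | 15,16-bis(TBDPS-oxy)-3-oxolabda-8(17),13Z-dien-19-al (4β-CH3, 4α-CHO) | C=C1CC[C@H]2[C@@](C)(CCC(=O)[C@@]2(C)C=O)[C@@H]1CC/C(=C/CO[Si](c4ccccc4)(c4ccccc4)C(C)(C)C)CO[Si](c4ccccc4)(c4ccccc4)C(C)(C)C
F2 | step 7 | 19-nor-4β-methyl-15,16-bis(TBDPS-oxy)labda-8(17),13Z-dien-3-one | C=C1CC[C@H]2[C@@](C)(CCC(=O)[C@@H]2C)[C@@H]1CC/C(=C/CO[Si](c4ccccc4)(c4ccccc4)C(C)(C)C)CO[Si](c4ccccc4)(c4ccccc4)C(C)(C)C
F3 | step 7 | 19-nor-3-(trimethylsilyloxy)-15,16-bis(TBDPS-oxy)labda-3,8(17),13Z-triene | C=C1CC[C@H]2[C@@](C)(CCC(O[Si](C)(C)C)=C2C)[C@@H]1CC/C(=C/CO[Si](c4ccccc4)(c4ccccc4)C(C)(C)C)CO[Si](c4ccccc4)(c4ccccc4)C(C)(C)C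
F4 | step 7 | 3β,4β-methano-3α-(trimethylsilyloxy)-4α-methyl compound (siloxycyclopropane, CH2 bridge on the β face) | C=C1CC[C@H]2[C@@](C)(CC[C@]3(O[Si](C)(C)C)C[C@]23C)[C@@H]1CC/C(=C/CO[Si](c4ccccc4)(c4ccccc4)C(C)(C)C)CO[Si](c4ccccc4)(c4ccccc4)C(C)(C)C
F5 | step 10 | 4β,19β-epoxy seven-membered 3β-alcohol | C=C1CC[C@H]2[C@@](C)(CC[C@H](O)[C@@H]3O[C@]23C)[C@@H]1CC/C(=C/CO[Si](c4ccccc4)(c4ccccc4)C(C)(C)C)CO[Si](c4ccccc4)(c4ccccc4)C(C)(C)C
F6 | step 10 | trimethylsilyl ether of F5 | C=C1CC[C@H]2[C@@](C)(CC[C@H](O[Si](C)(C)C)[C@@H]3O[C@]23C)[C@@H]1CC/C(=C/CO[Si](c4ccccc4)(c4ccccc4)C(C)(C)C)CO[Si](c4ccccc4)(c4ccccc4)C(C)(C)C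
F7 | step 10 | 3β-(trimethylsilyloxy)-15,16-bis(TBDPS-oxy)labda-8(17),13Z-dien-18-al | C=C1CC[C@H]2[C@@](C)(CC[C@H](O[Si](C)(C)C)[C@]2(C)C=O)[C@@H]1CC/C(=C/CO[Si](c4ccccc4)(c4ccccc4)C(C)(C)C)CO[Si](c4ccccc4)(c4ccccc4)C(C)(C)C
F8 | step 10 | 3β-hydroxy-15,16-bis(TBDPS-oxy)labda-8(17),13Z-dien-18-al | C=C1CC[C@H]2[C@@](C)(CC[C@H](O)[C@]2(C)C=O)[C@@H]1CC/C(=C/CO[Si](c4ccccc4)(c4ccccc4)C(C)(C)C)CO[Si](c4ccccc4)(c4ccccc4)C(C)(C)C
F9 | step 13 | 18-(TBS-oxy)-15,16-bis(TBDPS-oxy)labda-8(17),13Z-dien-3-one | C=C1CC[C@H]2[C@@](C)(CCC(=O)[C@]2(C)CO[Si](C)(C)C(C)(C)C)[C@@H]1CC/C(=C/CO[Si](c4ccccc4)(c4ccccc4)C(C)(C)C)CO[Si](c4ccccc4)(c4ccccc4)C(C)(C)C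
F10 | step 13 | 2β-hydroxy-18-(TBS-oxy)-15,16-bis(TBDPS-oxy)labda-8(17),13Z-dien-3-one | C=C1CC[C@H]2[C@@](C)(C[C@H](O)C(=O)[C@]2(C)CO[Si](C)(C)C(C)(C)C)[C@@H]1CC/C(=C/CO[Si](c4ccccc4)(c4ccccc4)C(C)(C)C)CO[Si](c4ccccc4)(c4ccccc4)C(C)(C)C
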